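**Retrosynthetic overview**
- Feature: number the benzene ring C1 (OH), C2 (tricosyl), C3 (H), C4 (OMe), C5 (H), C6 (OMe). The alkyl group on C2 and the 1,3-related oxygens on C4 and C6 are the imprint of a tetraketide grown from a C24 acyl starter. The acid terminus of that chain ends up as a carbon substituent on C1, the atom that must carry the third oxygen.
- C1–O is made last, from a C1 formyl group by aryl migration to a peroxide oxygen (Baeyer–Villiger/Dakin type). The formyl group comes from the resorcylate ester by reduction and re-oxidation.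
- The benzene ring is the only ring of the target. It is closed at C1–C2 by an amine-induced aldol aromatization of a diketo-dioxinone. The 1,3-dioxinone ring is bought, carried along as the mask of the carboxyl group and O6, and opened once the arene exists.
- The diketo-dioxinone is cut at C2–C3 into the Weinreb amide of tetracosanoic acid and the dianion of an acetonyl dioxinone. That dioxinone is made from 2,2,6-trimethyl-1,3-dioxin-4-one and acetyl chloride.

Key step: step 4

Remark: the target has no stereocentre, so no stereocontrol is needed. The C23 chain makes every intermediate waxy and poorly soluble in cold or protic media, so THF serves as co-solvent and several steps are run warm.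

**Step 1**
Reactants: 1 tetracosanoic acid
Product: 3 N-methoxy-N-methyltetracosanamide, via tetracosanoyl imidazole 2 (not isolated)
Conditions: CDI, THF, 45 °C; then MeNH(OMe)·HCl, 45 °C → rt
Reagents that add atoms: N,O-dimethylhydroxylamine hydrochloride, CNOC.Cl (the N(Me)OMe group of 3); 1,1'-carbonyldiimidazole, O=C(n1ccnc1)n1ccnc1 (the imidazolyl group of 2 only, none of it stays in 3)
Why: CDI converts the acid into the acyl imidazole with loss of CO2, and the hydroxylamine then displaces imidazole (acyl-imidazole amidation to a Weinreb amide), while warm THF keeps the waxy acid dissolved.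

**Step 2**
Reactants: 4 2,2,6-trimethyl-4H-1,3-dioxin-4-one; 5 acetyl chloride
Product: 7 2,2-dimethyl-6-(2-oxopropyl)-4H-1,3-dioxin-4-one, via lithium dienolate 6 (not isolated)
Conditions: LiN(SiMe3)2, THF, −78 °C; then AcCl (half an equivalent relative to 6), −78 °C; 1 M HCl quench
Reagents that add atoms: acetyl chloride 5, CC(=O)Cl (the acetyl group); lithium bis(trimethylsilyl)amide, [Li+].C[Si](C)(C)[N-][Si](C)(C)C (the lithium of 6 only, none of it stays in 7)
Why: Kinetic deprotonation of the C6 methyl group gives the cross-conjugated dienolate, which acetyl chloride acylates at the exocyclic gamma carbon (vinylogous Claisen-type acylation), and the second equivalent of dienolate takes up the acidic proton of 7 so that the acylation is not stopped by proton transfer.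

**Step 3**
Reactants: 7 2,2-dimethyl-6-(2-oxopropyl)-4H-1,3-dioxin-4-one; 3 N-methoxy-N-methyltetracosanamide
Product: 9 6-(2,4-dioxoheptacosyl)-2,2-dimethyl-4H-1,3-dioxin-4-one, via dilithium dianion 8 (not isolated)
Conditions: 7 (1.5 equiv), LiN(iPr)2 (3.1 equiv), THF, −78 °C; then 3 (1.0 equiv) as a warm dilute THF solution, −78 → −20 °C; 1 M HCl quench
Reagents that add atoms: lithium diisopropylamide, [Li+].CC(C)[N-]C(C)C (the lithium of 8 only, none of it stays in 9)
Why: The first equivalent of base removes a proton from the doubly activated CH2 and the second from the terminal CH3, so the dianion reacts at its last-formed, most basic carbon (Claisen-type acylation of a beta-dicarbonyl dianion, Weinreb ketone synthesis), and lithium chelation by the N-methoxy group holds the addition at the mono-acyl stage until the acid quench.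

**Step 4**
Reactants: 9 6-(2,4-dioxoheptacosyl)-2,2-dimethyl-4H-1,3-dioxin-4-one
Product: 11 7-hydroxy-2,2-dimethyl-5-tricosyl-4H-benzo[d][1,3]dioxin-4-one, via aldol carbinol 10 (not isolated)
Conditions: Et3N, CH2Cl2, rt; 1 M HCl wash
Reagents that add atoms: none
Why: Et3N reversibly deprotonates the CH2 between the dioxinone and the nearer ketone, and the extended dienolate carries charge on dioxinone C5 (future arene C1), which adds to the ketone carbonyl bearing the tricosyl chain (future C2) to give carbinol 10; E1cB loss of water and enolization of the remaining ketone (future C4) then give the arene. The closest known reaction type is the base-induced intramolecular aldol condensation and aromatization of diketo-dioxinones to isopropylidene-protected resorcylates, the flask version of the resorcylic acid fold of a tetraketide. The one new ring, the benzene ring, closes in a favoured 6-(enolexo)-exo-trig mode, and aromatization makes the closure irreversible. No stereocentre has to be controlled, since the carbinol carbon of 10 forms as a racemate and becomes sp2 on dehydration. The selectivity needed is C–C closure from C5 onto the distal ketone in place of Claisen attack on the carboxyl carbon or closure through an enol oxygen to a pyranone; the acetonide secures it by locking the carboxyl group and the O6 enol oxygen in one ring, so that no free acid or free enol is available, and attack on the nearer ketone would require a four-membered ring. The same mask leaves the new C4 hydroxyl as the only free phenol, which allows the stepwise methylation.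

**Step 5**
Reactants: 11 7-hydroxy-2,2-dimethyl-5-tricosyl-4H-benzo[d][1,3]dioxin-4-one
Product: 12 7-methoxy-2,2-dimethyl-5-tricosyl-4H-benzo[d][1,3]dioxin-4-one
Conditions: MeI, K2CO3, acetone/THF, 50 °C
Reagents that add atoms: iodomethane, CI
Why: Williamson ether synthesis on the only acidic OH, with carbonate in an aprotic medium leaving the acetonide lactone untouched.

**Step 6**
Reactants: 12 7-methoxy-2,2-dimethyl-5-tricosyl-4H-benzo[d][1,3]dioxin-4-one
Product: 13 methyl 2-hydroxy-4-methoxy-6-tricosylbenzoate
Conditions: NaOMe, MeOH/THF, 60 °C; aq. HCl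
Reagents that add atoms: sodium methoxide, [Na+].[O-]C
Why: Methoxide adds to the activated, planar lactone carbonyl (transesterification by addition–elimination), and the expelled hemiketal alkoxide collapses to acetone and the phenoxide, which makes the opening irreversible; methylating the para phenol first avoids a deactivating phenoxide.

**Step 7**
Reactants: 13 methyl 2-hydroxy-4-methoxy-6-tricosylbenzoate
Product: 14 methyl 2,4-dimethoxy-6-tricosylbenzoate
Conditions: MeI, K2CO3, DMF/THF, 55 °C
Reagents that add atoms: iodomethane, CI
Why: Williamson ether synthesis, in which the polar aprotic solvent and gentle heating overcome the hydrogen bond of the ortho hydroxyl to the ester.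

**Step 8**
Reactants: 14 methyl 2,4-dimethoxy-6-tricosylbenzoate
Product: 15 (2,4-dimethoxy-6-tricosylphenyl)methanol
Conditions: LiAlH4, THF, 0 °C → reflux; basic aqueous work-up
Reagents that add atoms: none
Why: Hydride reduction of an ester by the small, powerful LiAlH4 reaches the di-ortho-substituted carbonyl, the aryl ethers and alkyl chain are inert, and the non-acidic work-up protects the electron-rich benzylic alcohol.

**Step 9**
Reactants: 15 (2,4-dimethoxy-6-tricosylphenyl)methanol
Product: 16 2,4-dimethoxy-6-tricosylbenzaldehyde
Conditions: MnO2 (activated, excess), CH2Cl2, rt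
Reagents that add atoms: none
Why: Heterogeneous MnO2 oxidation is selective for benzylic alcohols, is fast on electron-rich ones and stops at the aldehyde under neutral conditions.

**Step 10**
Reactants: 16 2,4-dimethoxy-6-tricosylbenzaldehyde
Product: 18 2,4-dimethoxy-6-tricosylphenol, via aryl formate 17 (not isolated)
Conditions: mCPBA, CH2Cl2, 0 °C → rt; aq. Na2SO3 wash; then NaOH, MeOH/THF/H2O, rt, argon; aq. HCl
Reagents that add atoms: 3-chloroperoxybenzoic acid, O=C(OO)c1cccc(Cl)c1 (one oxygen atom)
Why: In this Baeyer–Villiger oxidation of an aryl aldehyde (Dakin-type), the aryl group in the Criegee adduct is enriched by the ortho and para methoxy groups and migrates to oxygen in preference to hydrogen, and the resulting formate 17 is saponified by acyl–oxygen cleavage under argon to the phenol.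

**Compound list**
1 | tetracosanoic acid | CCCCCCCCCCCCCCCCCCCCCCCC(=O)O | starting material
2 | 1-(1H-imidazol-1-yl)tetracosan-1-one (tetracosanoyl imidazole) | CCCCCCCCCCCCCCCCCCCCCCCC(=O)n1ccnc1 | intermediate
3 | N-methoxy-N-methyltetracosanamide | CCCCCCCCCCCCCCCCCCCCCCCC(=O)N(C)OC | intermediate
4 | 2,2,6-trimethyl-4H-1,3-dioxin-4-one | CC1=CC(=O)OC(C)(C)O1 | starting material
5 | acetyl chloride | CC(=O)Cl | starting material
6 | lithium 2,2-dimethyl-6-methylidene-1,3-dioxin-4-olate (lithium dienolate) | [Li+].C=C1C=C([O-])OC(C)(C)O1 | intermediate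
7 | 2,2-dimethyl-6-(2-oxopropyl)-4H-1,3-dioxin-4-one | CC(=O)CC1=CC(=O)OC(C)(C)O1 | intermediate
8 | dilithium dianion of 7 (dioxin-4-olate and terminal prop-2-en-2-olate) | [Li+].[Li+].C=C([O-])C=C1C=C([O-])OC(C)(C)O1 | intermediate
9 | 6-(2,4-dioxoheptacosyl)-2,2-dimethyl-4H-1,3-dioxin-4-one | CC1(C)OC(=O)C=C(CC(=O)CC(=O)CCCCCCCCCCCCCCCCCCCCCCC)O1 | intermediate
10 | 5-hydroxy-2,2-dimethyl-5-tricosyl-5,6-dihydro-4H-benzo[d][1,3]dioxine-4,7(8H)-dione (racemic, transient) | CCCCCCCCCCCCCCCCCCCCCCCC1(O)CC(=O)CC2=C1C(=O)OC(C)(C)O2 | intermediate
11 | 7-hydroxy-2,2-dimethyl-5-tricosyl-4H-benzo[d][1,3]dioxin-4-one | CC1(C)OC(=O)c2c(CCCCCCCCCCCCCCCCCCCCCCC)cc(O)cc2O1 | intermediate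
12 | 7-methoxy-2,2-dimethyl-5-tricosyl-4H-benzo[d][1,3]dioxin-4-one | CCCCCCCCCCCCCCCCCCCCCCCc1cc(OC)cc2OC(C)(C)OC(=O)c12 | intermediate
13 | methyl 2-hydroxy-4-methoxy-6-tricosylbenzoate | CCCCCCCCCCCCCCCCCCCCCCCc1cc(OC)cc(O)c1C(=O)OC | intermediate
14 | methyl 2,4-dimethoxy-6-tricosylbenzoate | CCCCCCCCCCCCCCCCCCCCCCCc1cc(OC)cc(OC)c1C(=O)OC | intermediate
15 | (2,4-dimethoxy-6-tricosylphenyl)methanol | CCCCCCCCCCCCCCCCCCCCCCCc1cc(OC)cc(OC)c1CO | intermediate
16 | 2,4-dimethoxy-6-tricosylbenzaldehyde | CCCCCCCCCCCCCCCCCCCCCCCc1cc(OC)cc(OC)c1C=O | intermediate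
17 | 2,4-dimethoxy-6-tricosylphenyl formate | CCCCCCCCCCCCCCCCCCCCCCCc1cc(OC)cc(OC)c1OC=O | intermediate
18 | 2,4-dimethoxy-6-tricosylphenol (CNP0228278.0) | CCCCCCCCCCCCCCCCCCCCCCCc1cc(OC)cc(OC)c1O | target

**Total step count:** 10
**Longest linear sequence:** 9 steps (steps 2–10 from 4; the branch from 1 through steps 1 and 3–10 has the same length)

**Steps most likely to fail**

**Step 3.** The waxy amide 3 may crystallise from THF in the cold. Acylation would then lag behind the decay of dianion 8 as the bath warms, and proton exchange would return 7.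
- The fallback sets out from 1 and 4 and comes back at 9. It replaces strong-base acylation of the long chain by soft enolization at 0 °C to rt, where the chain stays dissolved.
- Acid 1 is converted with oxalyl chloride and catalytic DMF in CH2Cl2 into tetracosanoyl chloride F1. Allyl hydrogen malonate is converted in the same way into allyl 3-chloro-3-oxopropanoate F2.
- Dienolate 6, made from 4 as in step 2, is acylated with F2 to give allyl 4-(2,2-dimethyl-4-oxo-4H-1,3-dioxin-6-yl)-3-oxobutanoate F3.
- MgCl2 and pyridine in CH2Cl2 enolize the beta-keto ester. F1 then acylates the carbon between ketone and ester to give allyl 2-[(2,2-dimethyl-4-oxo-4H-1,3-dioxin-6-yl)acetyl]-3-oxohexacosanoate F4.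
- Catalytic Pd(PPh3)4, a zerovalent palladium complex, with morpholine as allyl acceptor frees 2-[(2,2-dimethyl-4-oxo-4H-1,3-dioxin-6-yl)acetyl]-3-oxohexacosanoic acid F5. This acid loses CO2 spontaneously to give 9.

**Step 4.** The chain may close through an enol oxygen to a pyranone, the sensitive diketo-dioxinone may break down before it cyclizes, or the aldol adduct may stall before dehydration.
- The fallback sets out from 9 and comes back at 14. It forms the same C1–C2 bond on an open-chain ester instead of on the dioxinone.
- Heating 9 with methanol in toluene at 110 °C causes retro-hetero-Diels–Alder loss of acetone to the acylketene 3,5,7-trioxotriacont-1-en-1-one F6.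
- Methanol traps this ketene as methyl 3,5,7-trioxotriacontanoate F7.
- Cs2CO3 in MeOH followed by methanolic HCl brings about aldol closure and dehydration to methyl 2,4-dihydroxy-6-tricosylbenzoate F8.
- Excess MeI with K2CO3 in DMF methylates both phenols to give 14.

**Step 10.** Hydrogen may migrate in place of the aryl group, which would lead to the acid oxidation level. The peracid may oxidize the very electron-rich ring further, and the phenolate may be oxidized by air during saponification.
- The fallback sets out from 16 and comes back at 18. It exchanges the peracid–carbonyl adduct for a cationic benzylic hydroperoxide rearrangement.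
- MeMgBr in THF at 0 °C adds to 16 to give racemic 1-(2,4-dimethoxy-6-tricosylphenyl)ethan-1-ol F9.
- Aqueous H2O2 with catalytic p-TsOH in THF at 0 °C ionizes this electron-rich benzylic alcohol and captures the cation as 1-(2,4-dimethoxy-6-tricosylphenyl)ethyl hydroperoxide F10.
- An acid-induced aryl shift to oxygen (Hock-type rearrangement) and cleavage of the resulting hemiacetal give 18 without a basic step.

**Further compounds**
F1 | step 3 | tetracosanoyl chloride | CCCCCCCCCCCCCCCCCCCCCCCC(=O)Cl
F2 | step 3 | allyl 3-chloro-3-oxopropanoate | C=CCOC(=O)CC(=O)Cl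
F3 | step 3 | allyl 4-(2,2-dimethyl-4-oxo-4H-1,3-dioxin-6-yl)-3-oxobutanoate | C=CCOC(=O)CC(=O)CC1=CC(=O)OC(C)(C)O1
F4 | step 3 | allyl 2-[(2,2-dimethyl-4-oxo-4H-1,3-dioxin-6-yl)acetyl]-3-oxohexacosanoate | CCCCCCCCCCCCCCCCCCCCCCCC(=O)C(C(=O)OCC=C)C(=O)CC1=CC(=O)OC(C)(C)O1
F5 | step 3 | 2-[(2,2-dimethyl-4-oxo-4H-1,3-dioxin-6-yl)acetyl]-3-oxohexacosanoic acid | CCCCCCCCCCCCCCCCCCCCCCCC(=O)C(C(=O)O)C(=O)CC1=CC(=O)OC(C)(C)O1
F6 | step 4 | 3,5,7-trioxotriacont-1-en-1-one (acylketene) | CCCCCCCCCCCCCCCCCCCCCCCC(=O)CC(=O)CC(=O)C=C=O
F7 | step 4 | methyl 3,5,7-trioxotriacontanoate | CCCCCCCCCCCCCCCCCCCCCCCC(=O)CC(=O)CC(=O)CC(=O)OC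
F8 | step 4 | methyl 2,4-dihydroxy-6-tricosylbenzoate | CCCCCCCCCCCCCCCCCCCCCCCc1cc(O)cc(O)c1C(=O)OC
F9 | step 10 | 1-(2,4-dimethoxy-6-tricosylphenyl)ethan-1-ol (racemic) | CCCCCCCCCCCCCCCCCCCCCCCc1cc(OC)cc(OC)c1C(C)O
F10 | step 10 | 1-(2,4-dimethoxy-6-tricosylphenyl)ethyl hydroperoxide (racemic) | CCCCCCCCCCCCCCCCCCCCCCCc1cc(OC)cc(OC)c1C(C)OO
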